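Ring A has oxygen at C2′ and C4′, prenyl at C3′ and C5′, H at C6′ and the cinnamoyl group at C1′. With C1′–C6′ cut, ring A plus its ketone is the chain C6′HO–C5′H(prenyl)–C4′(=O)–C3′H(prenyl)–C2′(=O)–C1′H2–C(=O)–CH=CH–Ar. Its storable cyclic form is a 4-pyranone in which O1 bridges C2′ and C6′.
Disconnection 1 (last step), C1′–C6′: the ring A carbocycle comes from a 3,5-diprenyl-4-pyranone with H at C6 and a 2-oxo-4-arylbut-3-enyl chain at C2. The ring oxygen ends as 2′-OH and the pyranone C=O as 4′-OH.
Disconnection 2, C1′–C(=O): the lateral carbanion of 2-methyl-3,5-diprenyl-4-pyranone is joined to the Weinreb amide of O-silylated (E)-p-coumaric acid. Ring B and the E alkene are bought.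
Disconnection 3: the pyranone comes from the symmetrical ketone 2,10-dimethylundeca-2,9-dien-6-one, one C1 unit (C6′) and an acetyl unit (C2′, C1′). The ketone comes from acetonedicarboxylate and two prenyl bromides.
Ring order: ring B is purchased, the pyranone ring is closed in step 4, and ring A is made from the pyranone ring in step 8.

Key step: step 8

Remark on the chemistry: prenyl means 3-methylbut-2-en-1-yl; 1,3-dicarbonyl compounds are drawn as keto tautomers and the species of the alkaline last step as neutral compounds, although they are present as enolates and phenolates.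

Step 1
Reactants: 1 dimethyl 1,3-acetonedicarboxylate; 2 prenyl bromide (two equivalents)
Product: 3 dimethyl 2,4-bis(3-methylbut-2-enyl)-3-oxopentanedioate (mixture of diastereomers)
Conditions: NaH (1.05 equiv), THF, 0 °C, then 2 (1.05 equiv), rt; second round of NaH and 2 in the same flask
Reagents that add atoms: prenyl bromide 2, CC(C)=CCBr
Why: Twofold acetoacetic-ester-type SN2 alkylation, in which the untouched CH2 remains the more acidic and less hindered site after the first prenylation, so the second prenyl group should go to the other flank; the two new stereocentres are uncontrolled and are erased in step 2.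

Step 2
Reactants: 3 dimethyl 2,4-bis(3-methylbut-2-enyl)-3-oxopentanedioate
Product: 4 2,10-dimethylundeca-2,9-dien-6-one
Conditions: LiCl, H2O, DMSO, 140 °C
Reagents that add atoms: none
Why: Double Krapcho dealkoxycarbonylation, in which chloride takes off each ester methyl group by SN2 and the β-keto carboxylates lose CO2 in a neutral medium, so neither retro-Claisen cleavage by hydroxide nor acid-induced hydration of the trisubstituted alkenes can interfere.

Step 3
Reactants: 4 2,10-dimethylundeca-2,9-dien-6-one; 5 tert-butoxybis(dimethylamino)methane (Bredereck's reagent)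
Product: 6 (5E)-5-[(dimethylamino)methylidene]-2,10-dimethylundeca-2,9-dien-6-one
Conditions: 5 (1.5 equiv), toluene, 110 °C
Reagents that add atoms: Bredereck's reagent 5, CN(C)C(OC(C)(C)C)N(C)C
Why: Aminomethylenation of an α-methylene ketone with a reagent that releases tert-butoxide and a formamidinium ion and so condenses with plain dialkyl ketones that respond sluggishly to DMF acetals; the ketone is symmetrical, so no regiochemical question arises, the vinylogous amide is too weakly acidic at its α′ carbon to react twice, and the alkene geometry (expected E) is lost in step 4.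

Step 4
Reactants: 6 (5E)-5-[(dimethylamino)methylidene]-2,10-dimethylundeca-2,9-dien-6-one; 7 acetyl chloride
Product: 9 2-methyl-3,5-bis(3-methylbut-2-enyl)-4H-pyran-4-one, via acetylated enaminone 8 (not isolated)
Conditions: 7 (1.3 equiv), THF, −78 °C, then LiN(SiMe3)2 (2.5 equiv) dropwise; AcOH (excess), −78 °C to 50 °C
Reagents that add atoms: acetyl chloride 7, CC(=O)Cl
Why: In situ C-acylation of an enaminone α′-anion with an acid chloride followed by acid closure (a known γ-pyranone synthesis), in which the second equivalent of base stores 8 as its diketonate; in acetic acid the enol oxygen of the new acetyl group then adds to the aminomethylene carbon and expels dimethylamine, under acidity too weak to harm the prenyl groups.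

Step 5
Reactants: 10 methyl (E)-4-hydroxycinnamate
Product: 11 methyl (E)-3-[4-(tert-butyldimethylsilyloxy)phenyl]prop-2-enoate
Conditions: TBSCl, imidazole, DMF, rt
Reagents that add atoms: tert-butyldimethylsilyl chloride, CC(C)(C)[Si](C)(C)Cl
Why: Imidazole-promoted silylation of a phenol, which removes the proton that would quench the carbanion of step 7 and installs a group that alkali strips off in the last step without a separate deprotection.

Step 6
Reactants: 11 methyl (E)-3-[4-(tert-butyldimethylsilyloxy)phenyl]prop-2-enoate
Product: 12 (E)-3-[4-(tert-butyldimethylsilyloxy)phenyl]-N-methoxy-N-methylprop-2-enamide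
Conditions: MeNH(OMe)·HCl (1.6 equiv), iPrMgCl (3.2 equiv), THF, −20 to 0 °C
Reagents that add atoms: N,O-dimethylhydroxylamine hydrochloride, CNOC.Cl
Why: Weinreb amide formation by aminolysis of the ester with the chloromagnesium amide made from MeNH(OMe)·HCl and iPrMgCl, a 1,2-selective acyl substitution that should leave the E alkene and the aryl silyl ether untouched.

Step 7
Reactants: 9 2-methyl-3,5-bis(3-methylbut-2-enyl)-4H-pyran-4-one; 12 (E)-3-[4-(tert-butyldimethylsilyloxy)phenyl]-N-methoxy-N-methylprop-2-enamide
Product: 15 2-[(E)-4-(4-tert-butyldimethylsilyloxyphenyl)-2-oxobut-3-enyl]-3,5-bis(3-methylbut-2-enyl)-4H-pyran-4-one, via lithium dienolate 13 (not isolated), via lithium hemiaminal adduct 14 (not isolated)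
Conditions: LiN(SiMe3)2 (1.1 equiv), THF, −78 °C; 12 (1.1 equiv), −78 to −20 °C; AcOH, −78 °C
Reagents that add atoms: none
Why: Lateral (vinylogous) deprotonation of the 2-methyl group, the only site whose anion is delocalised onto the C4 oxygen, gives 13, which should add through its exocyclic carbon in 1,2-fashion to the Weinreb amide (lateral lithiation–acylation); the chelated adduct 14 lasts until the cold acidic quench, so the acidic product never meets base, and this rules out proton exchange, double addition and premature opening of the pyranone.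

Step 8
Reactants: 15 2-[(E)-4-(4-tert-butyldimethylsilyloxyphenyl)-2-oxobut-3-enyl]-3,5-bis(3-methylbut-2-enyl)-4H-pyran-4-one
Product: 18 (E)-1-[2,4-dihydroxy-3,5-bis(3-methylbut-2-enyl)phenyl]-3-(4-hydroxyphenyl)prop-2-en-1-one (target), via free phenol pyranone 16 (not isolated), via open formyl triketone 17 (not isolated)
Conditions: KOH (1 M aq, 6 equiv), MeOH–THF, degassed, Ar, 0 °C to rt; then aq AcOH, 0 °C, to pH 5
Reagents that add atoms: none
Why: Hydroxide should first cleave the aryl silyl ether (16) and then add to C6 of the pyranone, its only unsubstituted vinylogous-ester carbon, after which retro-oxa-Michael rupture of O1–C6 leaves the former ring oxygen on C2′ and uncovers the formyl group of 17. The C1′ methylene, acidified by the C2′ and cinnamoyl carbonyl groups, then attacks the formyl carbon in an intramolecular Knoevenagel-type aldol that forms C1′–C6′ and closes ring A as a six-membered carbocycle in the 6-(enolexo)-exo-trig mode, and loss of water with enolisation of C2′=O and C4′=O to the resorcinol makes the sequence irreversible. The closest known reaction type is the alkali-induced recyclisation of 2-(2-oxoalkyl)-6-alkyl-4-pyranones to acylresorcinols (polyketide-type aromatisation), from which this case differs in closing onto an aldehyde instead of a ketone. No stereocentre is formed and the E alkene is not touched. The selectivity needed is closure of C1′ onto C6′ rather than of C5′ onto the cinnamoyl carbonyl: the latter would make C5′ quaternary (prenyl and formyl), cannot aromatise and stays reversible, the aldehyde is the better electrophile, and the ring B phenoxide freed at the outset pushes charge into the enone and shields both its carbonyl and its β carbon. Working at or below room temperature should avoid loss of the formyl carbon as formate, which normally calls for hot alkali, the strongly basic medium holds the product as the open chalcone phenolate rather than the flavanone, and cold buffering with acetic acid spares the prenyl groups.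

Compound list
1 | dimethyl 1,3-acetonedicarboxylate (dimethyl 3-oxopentanedioate) | COC(=O)CC(=O)CC(=O)OC | starting material
2 | prenyl bromide (1-bromo-3-methylbut-2-ene) | CC(C)=CCBr | starting material
3 | dimethyl 2,4-bis(3-methylbut-2-enyl)-3-oxopentanedioate, diastereomer mixture | COC(=O)C(CC=C(C)C)C(=O)C(CC=C(C)C)C(=O)OC | intermediate
4 | 2,10-dimethylundeca-2,9-dien-6-one | CC(C)=CCCC(=O)CCC=C(C)C | intermediate
5 | tert-butoxybis(dimethylamino)methane (Bredereck's reagent) | CN(C)C(OC(C)(C)C)N(C)C | starting material
6 | (5E)-5-[(dimethylamino)methylidene]-2,10-dimethylundeca-2,9-dien-6-one | CN(C)/C=C(\CC=C(C)C)C(=O)CCC=C(C)C | intermediate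
7 | acetyl chloride | CC(=O)Cl | starting material
8 | (5E)-7-acetyl-5-[(dimethylamino)methylidene]-2,10-dimethylundeca-2,9-dien-6-one, racemic, not isolated | CN(C)/C=C(\CC=C(C)C)C(=O)C(CC=C(C)C)C(C)=O | intermediate
9 | 2-methyl-3,5-bis(3-methylbut-2-enyl)-4H-pyran-4-one | CC1=C(CC=C(C)C)C(=O)C(CC=C(C)C)=CO1 | intermediate
10 | methyl (E)-4-hydroxycinnamate | COC(=O)/C=C/c1ccc(O)cc1 | starting material
11 | methyl (E)-3-[4-(tert-butyldimethylsilyloxy)phenyl]prop-2-enoate | COC(=O)/C=C/c1ccc(O[Si](C)(C)C(C)(C)C)cc1 | intermediate
12 | (E)-3-[4-(tert-butyldimethylsilyloxy)phenyl]-N-methoxy-N-methylprop-2-enamide | CON(C)C(=O)/C=C/c1ccc(O[Si](C)(C)C(C)(C)C)cc1 | intermediate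
13 | lithium 2-methylidene-3,5-bis(3-methylbut-2-enyl)-2H-pyran-4-olate, not isolated | [Li]OC1=C(CC=C(C)C)C(=C)OC=C1CC=C(C)C | intermediate
14 | lithium alkoxide of the tetrahedral adduct of 13 and 12, racemic, not isolated | CON(C)C(O[Li])(CC1=C(CC=C(C)C)C(=O)C(CC=C(C)C)=CO1)/C=C/c1ccc(O[Si](C)(C)C(C)(C)C)cc1 | intermediate
15 | 2-[(E)-4-(4-tert-butyldimethylsilyloxyphenyl)-2-oxobut-3-enyl]-3,5-bis(3-methylbut-2-enyl)-4H-pyran-4-one | O=C1C(CC=C(C)C)=COC(CC(=O)/C=C/c2ccc(O[Si](C)(C)C(C)(C)C)cc2)=C1CC=C(C)C | intermediate
16 | 2-[(E)-4-(4-hydroxyphenyl)-2-oxobut-3-enyl]-3,5-bis(3-methylbut-2-enyl)-4H-pyran-4-one, not isolated | O=C1C(CC=C(C)C)=COC(CC(=O)/C=C/c2ccc(O)cc2)=C1CC=C(C)C | intermediate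
17 | (8E)-9-(4-hydroxyphenyl)-2,4-bis(3-methylbut-2-enyl)-3,5,7-trioxonon-8-enal, not isolated | O=CC(CC=C(C)C)C(=O)C(CC=C(C)C)C(=O)CC(=O)/C=C/c1ccc(O)cc1 | intermediate
18 | (E)-1-[2,4-dihydroxy-3,5-bis(3-methylbut-2-enyl)phenyl]-3-(4-hydroxyphenyl)prop-2-en-1-one | CC(C)=CCc1cc(C(=O)/C=C/c2ccc(O)cc2)c(O)c(CC=C(C)C)c1O | target

Total step count: 8. Longest linear sequence: 6 steps (1, 2, 3, 4, 7, 8).

Steps most likely to fail

Step 8.
- **What may go wrong:** Hydroxide may attack the cinnamoyl enone by conjugate addition followed by retro-aldol cleavage. The opened chain may also close through carbon or oxygen onto the enone before the C1′–C6′ aldol takes place. Either process drains material away from ring A formation.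
- **Fallback (sets out from 9, comes back at 18):** The enone is kept out of the ring transformation and the chalcone alkene is built last.
  - Dienolate 13, made from 9 as in step 7, is acylated with N-methoxy-N-methylacetamide to give 2-(2-oxopropyl)-3,5-bis(3-methylbut-2-enyl)-4H-pyran-4-one F1.
  - Aqueous KOH should recyclise this enone-free and silyl-free pyranone, the parent case of the reaction type, to 1-[2,4-dihydroxy-3,5-bis(3-methylbut-2-enyl)phenyl]ethanone F2.
  - A Claisen–Schmidt condensation of F2 with commercial 4-hydroxybenzaldehyde (excess KOH, EtOH–H2O, rt) then forms the E enone and gives 18.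

Step 7.
- **What may go wrong:** The soft dienolate may add in conjugate fashion to the cinnamoyl acceptor. Its 1,2-addition to the electron-rich amide may also be so slow that proton exchange and decomposition of the carbanion take over.
- **Fallback (sets out from 12 and 9, comes back at 15):** Acylation is replaced by aldol addition and oxidation.
  - Amide 12 is reduced with iBu2AlH (THF, −78 °C) to (E)-3-[4-(tert-butyldimethylsilyloxy)phenyl]prop-2-enal F3.
  - Dienolate 13 should add at −78 °C to the far more electrophilic aldehyde carbonyl to give racemic 2-[(E)-4-(4-tert-butyldimethylsilyloxyphenyl)-2-hydroxybut-3-enyl]-3,5-bis(3-methylbut-2-enyl)-4H-pyran-4-one F4.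
  - MnO2 in CH2Cl2 oxidises the allylic alcohol of F4 to the ketone 15.

Step 4.
- **What may go wrong:** The hindered secondary enolate may be acylated on oxygen. The base may also consume the acetyl chloride through ketene formation. Both would leave the enaminone unchanged after the acidic stage.
- **Fallback (sets out from 4, comes back at 9):** A β-dicarbonyl dianion and a non-chloride acetyl donor are used instead.
  - Claisen formylation of 4 (ethyl formate, NaH, THF) gives 7-methyl-2-(3-methylbut-2-enyl)-3-oxooct-6-enal F5, present as its hydroxymethylene tautomer.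
  - Its dianion (LiN(iPr)2, 2.2 equiv, THF, 0 °C) reacts only at the strongly nucleophilic α′ carbon with N-methoxy-N-methylacetamide to give 4-acetyl-7-methyl-2-(3-methylbut-2-enyl)-3-oxooct-6-enal F6.
  - Warming F6 in acetic acid should cyclodehydrate it to 9.

Further compounds
F1 | step 8 | 2-(2-oxopropyl)-3,5-bis(3-methylbut-2-enyl)-4H-pyran-4-one | CC(=O)CC1=C(CC=C(C)C)C(=O)C(CC=C(C)C)=CO1
F2 | step 8 | 1-[2,4-dihydroxy-3,5-bis(3-methylbut-2-enyl)phenyl]ethanone | CC(=O)c1cc(CC=C(C)C)c(O)c(CC=C(C)C)c1O
F3 | step 7 | (E)-3-[4-(tert-butyldimethylsilyloxy)phenyl]prop-2-enal | O=C/C=C/c1ccc(O[Si](C)(C)C(C)(C)C)cc1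
F4 | step 7 | 2-[(E)-4-(4-tert-butyldimethylsilyloxyphenyl)-2-hydroxybut-3-enyl]-3,5-bis(3-methylbut-2-enyl)-4H-pyran-4-one, racemic | O=C1C(CC=C(C)C)=COC(CC(O)/C=C/c2ccc(O[Si](C)(C)C(C)(C)C)cc2)=C1CC=C(C)C
F5 | step 4 | 7-methyl-2-(3-methylbut-2-enyl)-3-oxooct-6-enal | O=CC(CC=C(C)C)C(=O)CCC=C(C)C
F6 | step 4 | 4-acetyl-7-methyl-2-(3-methylbut-2-enyl)-3-oxooct-6-enal | O=CC(CC=C(C)C)C(=O)C(C(C)=O)CC=C(C)C
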